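**Plan**

1. Retrosynthesis: ring B is stripped first (C15 silyl ether, C8=C17 methylene, C7 acetate), then the C4–CH3 and C5–H bonds (reductive methylation of a C4=C5 unsaturated ester), then ring A is opened at C4=C5 and C10–C1, and last the C9–C11 bond is cut.
2. Forward: ring B is bought as the mono-ketal enone of cyclohexane-1,4-dione (carbonyl = C5, ketal = C8) and receives its C10 methyl; the side chain (from 4-bromobut-1-yne) enters at C9 by copper-catalysed asymmetric conjugate addition and the C5–C10 enolate is stored as its silyl ether; ring A, the only ring that has to be built, is closed last.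
3. Enabling feature: C10 (quaternary, methyl-bearing) is the alpha carbon and C5 the carbonyl carbon of a ring B ketone, and the ester sits on C4 next to ring-fusion carbon C5. Ring A is therefore the four-carbon bridge C1–C4 between an enolate carbon and a ketone carbon, and a 2-phosphonopenta-2,4-dienoate should deliver it in one flask (C10–C1 by 1,6-addition, C4=C5 by intramolecular Horner–Wadsworth–Emmons olefination).
4. Stereochemistry: C9 from the chiral copper catalyst; C10 by attack anti to the C9 chain; C5 (trans fusion) and C4 (methyl equatorial, ester axial) together from Li/NH3 reduction–methylation of the C4=C5 enoate; C7 by axial enolate hydroxylation, then Mitsunobu inversion; the 13E alkene from syn carboalumination.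

Key step: step 8

Remark on names: bicyclic compounds carry labdane locants (ring A = C1–C5 and C10; ring B = C5–C10; C17 on C8, C18 and C19 on C4, C20 on C10) and β is the face of the C10 methyl group; monocyclic precursors are named as 1,4-dioxaspiro[4.5]decanes, whose C5, C6, C7, C8, C9, C10 become labdane C8, C9, C10, C5, C6, C7.

**Route**

Step 1
Reactants: 1 1,4-dioxaspiro[4.5]dec-6-en-8-one
Product: 2 7-iodo-1,4-dioxaspiro[4.5]dec-6-en-8-one
Conditions: I2, pyridine, CH2Cl2, 0 °C to rt
Reagents that add atoms: iodine, II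
Why: Pyridine-mediated α-iodination of a cyclohexenone (conjugate addition of pyridine, iodination of the enolate, elimination) should place iodine on the future C10 without touching the ketal.

Step 2
Reactants: 2 7-iodo-1,4-dioxaspiro[4.5]dec-6-en-8-one
Product: 3 7-methyl-1,4-dioxaspiro[4.5]dec-6-en-8-one
Conditions: MeB(OH)2, Pd(OAc)2 (cat.), SPhos, K3PO4, toluene/H2O, 90 °C
Reagents that add atoms: methylboronic acid, CB(O)O
Why: Suzuki–Miyaura coupling of an α-iodoenone with methylboronic acid should install the future C20 methyl on the enone α-carbon under conditions that the ketal tolerates.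

Step 3
Reactants: 4 4-bromobut-1-yne
Product: 6 methyl (2E)-5-bromo-3-methylpent-2-enoate, via alkenylalane 5 (not isolated)
Conditions: Me3Al, Cp2ZrCl2 (cat.), CH2Cl2, 0 °C to rt; then ClCO2Me, 0 °C
Reagents that add atoms: trimethylaluminium, C[Al](C)C; methyl chloroformate, COC(=O)Cl
Why: Zirconium-catalysed Negishi carboalumination adds CH3 and Al syn across the terminal alkyne with the methyl on the inner carbon, and acylation of the alkenylalane with retention should fix the E geometry of the later C13=C14 bond.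

Step 4
Reactants: 6 methyl (2E)-5-bromo-3-methylpent-2-enoate
Product: 7 (2E)-5-bromo-3-methylpent-2-en-1-ol
Conditions: i-Bu2AlH, CH2Cl2, −78 °C
Reagents that add atoms: none
Why: 1,2-Reduction of the conjugated ester by i-Bu2AlH should give the allylic alcohol and leave the primary bromide and the alkene geometry unchanged.

Step 5
Reactants: 7 (2E)-5-bromo-3-methylpent-2-en-1-ol
Product: 8 [(2E)-5-bromo-3-methylpent-2-en-1-yl]oxy(triisopropyl)silane
Conditions: i-Pr3SiCl, imidazole, DMF, rt
Reagents that add atoms: chlorotriisopropylsilane, CC(C)[Si](Cl)(C(C)C)C(C)C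
Why: Silylation of the primary allylic alcohol gives an ether that should survive Grignard formation, Li/NH3, aqueous acid and the titanium reagent, and that fluoride removes at the end.

Step 6
Reactants: 3 7-methyl-1,4-dioxaspiro[4.5]dec-6-en-8-one; 8 [(2E)-5-bromo-3-methylpent-2-en-1-yl]oxy(triisopropyl)silane
Product: 11 (6R)-7-methyl-6-[(3E)-3-methyl-5-(triisopropylsilyloxy)pent-3-en-1-yl]-8-(trimethylsilyloxy)-1,4-dioxaspiro[4.5]dec-7-ene, via Grignard reagent 9 (not isolated), via bromomagnesium enolate 10 (not isolated)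
Conditions: 8, Mg, THF, rt; then 3, CuBr·SMe2 (5 mol %), chiral ferrocenyl diphosphine (Josiphos type, 6 mol %), Me3SiCl, t-BuOMe, −78 °C; Et3N
Reagents that add atoms: chlorotrimethylsilane, C[Si](C)(C)Cl
Why: Copper-catalysed asymmetric conjugate addition of the Grignard reagent to the α-methyl enone should set C9 (the ligand antipode is chosen so that the chain enters the β face, 6R), and silylation in situ stores the C5–C10 enolate regiospecifically.

Step 7
Reactants: 12 trimethyl phosphonoacetate; 13 acrolein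
Product: 14 methyl (2E)-2-(dimethoxyphosphoryl)penta-2,4-dienoate
Conditions: TiCl4, N-methylmorpholine, THF, 0 °C
Reagents that add atoms: none
Why: Titanium-mediated Knoevenagel condensation of the phosphonoacetate with the enal should give the doubly activated diene, which is used fresh and whose alkene geometry is lost in the next step.

Step 8
Reactants: 11 (6R)-7-methyl-6-[(3E)-3-methyl-5-(triisopropylsilyloxy)pent-3-en-1-yl]-8-(trimethylsilyloxy)-1,4-dioxaspiro[4.5]dec-7-ene; 14 methyl (2E)-2-(dimethoxyphosphoryl)penta-2,4-dienoate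
Product: 17 methyl 8,8-ethylenedioxy-15-(triisopropylsilyloxy)-17,18-dinorlabda-2,4,13E-trien-19-oate, via lithium enolate 15 (not isolated), via lithiated 1,6-adduct 16 (not isolated)
Conditions: MeLi, THF, 0 °C to rt; then 14, −78 °C to 50 °C
Reagents that add atoms: none
Why: MeLi cleaves the silyl enol ether to lithium enolate 15, whose C10 should add to the terminal CH2 (the future C1) of 14 in a vinylogous Michael (1,6-) addition, and the phosphonate- and ester-stabilised allylic carbanion 16 then attacks the C5 carbonyl and loses dimethyl phosphate, an intramolecular Horner–Wadsworth–Emmons olefination that creates C4=C5. The closest known reaction type is the cyclohexadiene annulation of ketone enolates with buta-1,3-dienyl phosphonium salts or phosphonates (conjugate addition, then intramolecular Wittig or HWE olefination). Ring A is closed by a 6-exo-trig attack of carbanion carbon C4 on carbonyl carbon C5, with the C2=C3 bond of the allyl anion inside the ring after E/Z equilibration of the delocalised anion. The only new stereocentre is C10: the C9 chain should sit pseudo-axial to avoid allylic strain with the C10 methyl and the C8 ketal, so the acceptor enters on the opposite (α) face and the methyl ends up β, cis to the C9 chain. The step needs 1,6- and not 1,4-addition, which the steric demand of the tetrasubstituted enolate at the unhindered CH2 terminus should secure, and only the 1,6-adduct can close a six-membered ring and leave irreversibly as the enoate. Carbon–carbon bond formation at C10 alone is secured by the regiospecific enolate made in step 6.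

Step 9
Reactants: 17 methyl 8,8-ethylenedioxy-15-(triisopropylsilyloxy)-17,18-dinorlabda-2,4,13E-trien-19-oate
Product: 18 methyl 8,8-ethylenedioxy-15-(triisopropylsilyloxy)-17,18-dinorlabda-4,13E-dien-19-oate
Conditions: 2-nitrobenzenesulfonohydrazide, Et3N, CH2Cl2, rt
Reagents that add atoms: none
Why: Diimide reduction transfers H2 concertedly to the least substituted, unpolarised C2=C3 bond and should spare the tetrasubstituted enoate and the trisubstituted side-chain alkene.

Step 10
Reactants: 18 methyl 8,8-ethylenedioxy-15-(triisopropylsilyloxy)-17,18-dinorlabda-4,13E-dien-19-oate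
Product: 20 methyl 8,8-ethylenedioxy-15-(triisopropylsilyloxy)-17-norlabd-13E-en-19-oate (5α-H; 4α-methyl), via lithium ester enolate 19 (not isolated)
Conditions: Li, NH3 (l), THF, t-BuOH (1 equiv), −78 °C; then MeI, −78 to −33 °C
Reagents that add atoms: iodomethane, CI
Why: In this Birch-type reductive alkylation the C4=C5 enoate takes up two electrons, axial protonation at C5 on the α face should give the trans-fused ester enolate, and MeI attacks C4 from the equatorial α face anti to the axial C10 methyl, so the new methyl is α and the ester β.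

Step 11
Reactants: 20 methyl 8,8-ethylenedioxy-15-(triisopropylsilyloxy)-17-norlabd-13E-en-19-oate
Product: 21 methyl 8-oxo-15-(triisopropylsilyloxy)-17-norlabd-13E-en-19-oate
Conditions: TsOH·H2O (cat.), acetone/H2O, 40 °C
Reagents that add atoms: water, O
Why: Acid-catalysed ketal hydrolysis frees the C8 ketone, and the hindered triisopropylsilyl ether and the C9 centre (already equatorial, the stable epimer) should be unaffected.

Step 12
Reactants: 21 methyl 8-oxo-15-(triisopropylsilyloxy)-17-norlabd-13E-en-19-oate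
Product: 23 methyl 7α-hydroxy-8-oxo-15-(triisopropylsilyloxy)-17-norlabd-13E-en-19-oate, via potassium enolate 22 (not isolated)
Conditions: KN(SiMe3)2, THF, −78 °C; then 3-phenyl-2-(phenylsulfonyl)oxaziridine, −78 °C; aq. NH4Cl
Reagents that add atoms: 3-phenyl-2-(phenylsulfonyl)oxaziridine, O=S(=O)(c1ccccc1)N1OC1c1ccccc1
Why: Kinetic deprotonation should occur at C7 (C9 is tertiary and hindered, C4 has no hydrogen) and the Davis oxidation of the enolate proceeds by axial attack on the α face, giving the 7α alcohol.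

Step 13
Reactants: 23 methyl 7α-hydroxy-8-oxo-15-(triisopropylsilyloxy)-17-norlabd-13E-en-19-oate
Product: 24 methyl 7β-acetoxy-8-oxo-15-(triisopropylsilyloxy)-17-norlabd-13E-en-19-oate
Conditions: AcOH, PPh3, i-PrO2CN=NCO2i-Pr, toluene, 0 °C to rt
Reagents that add atoms: acetic acid, CC(=O)O
Why: In the Mitsunobu reaction acetate displaces the activated axial 7α oxygen by SN2 (helped by the adjacent carbonyl), which should invert C7 to the equatorial 7β acetate.

Step 14
Reactants: 24 methyl 7β-acetoxy-8-oxo-15-(triisopropylsilyloxy)-17-norlabd-13E-en-19-oate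
Product: 25 methyl 7β-acetoxy-15-(triisopropylsilyloxy)labda-8(17),13E-dien-19-oate
Conditions: Zn, CH2Br2, TiCl4, THF/CH2Cl2, 0 °C to rt
Reagents that add atoms: dibromomethane, BrCBr
Why: Lombardo methylenation is non-basic, so the enolisable α-acetoxy ketone should become the C8=C17 alkene without epimerisation at C7 or C9 and without attack on the two esters.

Step 15
Reactants: 25 methyl 7β-acetoxy-15-(triisopropylsilyloxy)labda-8(17),13E-dien-19-oate
Product: 26 methyl (4S,5R,7S,9R,10R)-7-acetoxy-15-hydroxylabda-8(17),13E-dien-19-oate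
Conditions: Bu4NF, AcOH, THF, 0 °C to rt
Reagents that add atoms: none
Why: Fluoride-mediated desilylation cleaves the primary Si–O bond, and buffering with acetic acid should protect the allylic acetate and the methyl ester.

**Compound list**

1 | 1,4-dioxaspiro[4.5]dec-6-en-8-one | O=C1C=CC2(CC1)OCCO2 | starting material
2 | 7-iodo-1,4-dioxaspiro[4.5]dec-6-en-8-one | O=C1C(I)=CC2(CC1)OCCO2 | intermediate
3 | 7-methyl-1,4-dioxaspiro[4.5]dec-6-en-8-one | O=C1C(C)=CC2(CC1)OCCO2 | intermediate
4 | 4-bromobut-1-yne | C#CCCBr | starting material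
5 | (E)-(4-bromo-2-methylbut-1-en-1-yl)dimethylalane | C[Al](C)/C=C(\C)CCBr | intermediate
6 | methyl (2E)-5-bromo-3-methylpent-2-enoate | COC(=O)/C=C(\C)CCBr | intermediate
7 | (2E)-5-bromo-3-methylpent-2-en-1-ol | OC/C=C(\C)CCBr | intermediate
8 | [(2E)-5-bromo-3-methylpent-2-en-1-yl]oxy(triisopropyl)silane | CC(C)[Si](OC/C=C(\C)CCBr)(C(C)C)C(C)C | intermediate
9 | [(3E)-3-methyl-5-(triisopropylsilyloxy)pent-3-en-1-yl]magnesium bromide | Br[Mg]CC/C(C)=C/CO[Si](C(C)C)(C(C)C)C(C)C | intermediate
10 | bromomagnesium enolate of (6R)-7-methyl-6-[(3E)-3-methyl-5-(triisopropylsilyloxy)pent-3-en-1-yl]-1,4-dioxaspiro[4.5]decan-8-one | Br[Mg]OC1=C(C)[C@@H](CC/C(C)=C/CO[Si](C(C)C)(C(C)C)C(C)C)C2(CC1)OCCO2 | intermediate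
11 | (6R)-7-methyl-6-[(3E)-3-methyl-5-(triisopropylsilyloxy)pent-3-en-1-yl]-8-(trimethylsilyloxy)-1,4-dioxaspiro[4.5]dec-7-ene | C[Si](C)(C)OC1=C(C)[C@@H](CC/C(C)=C/CO[Si](C(C)C)(C(C)C)C(C)C)C2(CC1)OCCO2 | intermediate
12 | trimethyl phosphonoacetate | COC(=O)CP(=O)(OC)OC | starting material
13 | acrolein | C=CC=O | starting material
14 | methyl (2E)-2-(dimethoxyphosphoryl)penta-2,4-dienoate | C=C/C=C(/P(=O)(OC)OC)C(=O)OC | intermediate
15 | lithium enolate corresponding to 11 | [Li]OC1=C(C)[C@@H](CC/C(C)=C/CO[Si](C(C)C)(C(C)C)C(C)C)C2(CC1)OCCO2 | intermediate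
16 | lithiated 1,6-adduct (C5 ketone; C10 carries β-methyl and the C1–C4 chain with the phosphonate/ester carbanion at C4) | O=C1CCC2(OCCO2)[C@H](CC/C(C)=C/CO[Si](C(C)C)(C(C)C)C(C)C)[C@@]1(C)C/C=C\[C-](C(=O)OC)P(=O)(OC)OC.[Li+] | intermediate
17 | methyl 8,8-ethylenedioxy-15-(triisopropylsilyloxy)-17,18-dinorlabda-2,4,13E-trien-19-oate | COC(=O)C1=C2CCC3(OCCO3)[C@H](CC/C(C)=C/CO[Si](C(C)C)(C(C)C)C(C)C)[C@@]2(C)CC=C1 | intermediate
18 | methyl 8,8-ethylenedioxy-15-(triisopropylsilyloxy)-17,18-dinorlabda-4,13E-dien-19-oate | COC(=O)C1=C2CCC3(OCCO3)[C@H](CC/C(C)=C/CO[Si](C(C)C)(C(C)C)C(C)C)[C@@]2(C)CCC1 | intermediate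
19 | lithium ester enolate at C4 of the 5α-H reduced ester (drawn as carbanion) | [Li+].COC(=O)[C-]1CCC[C@]2(C)[C@@H](CC/C(C)=C/CO[Si](C(C)C)(C(C)C)C(C)C)C3(OCCO3)CC[C@@H]12 | intermediate
20 | methyl 8,8-ethylenedioxy-15-(triisopropylsilyloxy)-17-norlabd-13E-en-19-oate | C1COC2(O1)CC[C@@H]3[C@](C)(CCC[C@]3(C)C(=O)OC)[C@H]2CC/C(C)=C/CO[Si](C(C)C)(C(C)C)C(C)C | intermediate
21 | methyl 8-oxo-15-(triisopropylsilyloxy)-17-norlabd-13E-en-19-oate | O=C1CC[C@@H]2[C@](C)(CCC[C@]2(C)C(=O)OC)[C@H]1CC/C(C)=C/CO[Si](C(C)C)(C(C)C)C(C)C | intermediate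
22 | potassium C7=C8 enolate of 21 | [K]OC1=CC[C@@H]2[C@](C)(CCC[C@]2(C)C(=O)OC)[C@H]1CC/C(C)=C/CO[Si](C(C)C)(C(C)C)C(C)C | intermediate
23 | methyl 7α-hydroxy-8-oxo-15-(triisopropylsilyloxy)-17-norlabd-13E-en-19-oate | O=C1[C@H](O)C[C@@H]2[C@](C)(CCC[C@]2(C)C(=O)OC)[C@H]1CC/C(C)=C/CO[Si](C(C)C)(C(C)C)C(C)C | intermediate
24 | methyl 7β-acetoxy-8-oxo-15-(triisopropylsilyloxy)-17-norlabd-13E-en-19-oate | O=C1[C@@H](OC(C)=O)C[C@@H]2[C@](C)(CCC[C@]2(C)C(=O)OC)[C@H]1CC/C(C)=C/CO[Si](C(C)C)(C(C)C)C(C)C | intermediate
25 | methyl 7β-acetoxy-15-(triisopropylsilyloxy)labda-8(17),13E-dien-19-oate | C=C1[C@@H](OC(C)=O)C[C@@H]2[C@](C)(CCC[C@]2(C)C(=O)OC)[C@H]1CC/C(C)=C/CO[Si](C(C)C)(C(C)C)C(C)C | intermediate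
26 | methyl (4S,5R,7S,9R,10R)-7-acetoxy-15-hydroxylabda-8(17),13E-dien-19-oate | C=C1[C@@H](OC(C)=O)C[C@@H]2[C@](C)(CCC[C@]2(C)C(=O)OC)[C@H]1CC/C(C)=C/CO | target

**Summary**

Total step count: 15. Longest linear sequence: 12 steps (from 4-bromobut-1-yne: steps 3, 4, 5, 6, 8, 9, 10, 11, 12, 13, 14, 15).

Steps most likely to fail:

1. Step 8. The hindered enolate may add at the inner β-carbon of the diene (1,4-addition), or the stabilised carbanion may fail to olefinate the congested C5 ketone. The fallback sets out from 11 and builds the bridge stepwise. MeLi and allyl iodide should give 7-allyl-7-methyl-6-[(3E)-3-methyl-5-(triisopropylsilyloxy)pent-3-en-1-yl]-1,4-dioxaspiro[4.5]decan-8-one F2 (allyl anti to the C6 chain). Rhodium-catalysed hydroboration of the terminal alkene (catecholborane, RhCl(PPh3)3; then NaBO3·4H2O) gives the primary alcohol F3. I2, PPh3 and imidazole give the iodide F4. Alkylation of the sodium salt of 12 (NaH, DMF) gives the keto phosphonate F5. Intramolecular Horner–Wadsworth–Emmons olefination (NaH, THF, 60 °C) then returns the route at 18, so that step 9 is not needed.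

2. Step 6. Conjugate addition to the α-methyl enone next to the ketal may be slow and the facial discrimination by the ligand poor. The fallback sets out from 1, the unmethylated enone and a better acceptor. The same copper/ferrocenyl diphosphine system and Grignard reagent 9 (made from 8), followed by quenching of the enolate with MeI in the presence of DMPU, should give trans-7-methyl-6-[(3E)-3-methyl-5-(triisopropylsilyloxy)pent-3-en-1-yl]-1,4-dioxaspiro[4.5]decan-8-one F1. Silylation under equilibrating conditions (Me3SiCl, NaI, Et3N, MeCN) toward the more substituted enol ether brings the route back at 11; steps 1 and 2 fall away.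

3. Step 13. The activated axial oxygen may leave by E2 elimination toward the conjugated C6=C7 enone, or the ketone may enolise, instead of SN2 inversion. The fallback sets out from 23 and sets C7 by hydride reduction. Methylenation (Zn, CH2Br2, TiCl4) should give methyl 7α-hydroxy-15-(triisopropylsilyloxy)labda-8(17),13E-dien-19-oate F6. Allylic oxidation with MnO2 gives methyl 7-oxo-15-(triisopropylsilyloxy)labda-8(17),13E-dien-19-oate F7. Luche reduction (NaBH4, CeCl3·7H2O, MeOH, −78 °C; axial hydride delivery on the α face) should give methyl 7β-hydroxy-15-(triisopropylsilyloxy)labda-8(17),13E-dien-19-oate F8. Acetylation (Ac2O, pyridine, DMAP) returns the route at 25.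

Further compounds
F1 | step 6 | trans-7-methyl-6-[(3E)-3-methyl-5-(triisopropylsilyloxy)pent-3-en-1-yl]-1,4-dioxaspiro[4.5]decan-8-one | O=C1CCC2(OCCO2)[C@H](CC/C(C)=C/CO[Si](C(C)C)(C(C)C)C(C)C)[C@H]1C
F2 | step 8 | 7-allyl-7-methyl-6-[(3E)-3-methyl-5-(triisopropylsilyloxy)pent-3-en-1-yl]-1,4-dioxaspiro[4.5]decan-8-one (allyl anti to the C6 chain) | C=CC[C@@]1(C)C(=O)CCC2(OCCO2)[C@@H]1CC/C(C)=C/CO[Si](C(C)C)(C(C)C)C(C)C
F3 | step 8 | 7-(3-hydroxypropyl) analogue of F2 | OCCC[C@@]1(C)C(=O)CCC2(OCCO2)[C@@H]1CC/C(C)=C/CO[Si](C(C)C)(C(C)C)C(C)C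
F4 | step 8 | 7-(3-iodopropyl) analogue of F2 | ICCC[C@@]1(C)C(=O)CCC2(OCCO2)[C@@H]1CC/C(C)=C/CO[Si](C(C)C)(C(C)C)C(C)C
F5 | step 8 | keto phosphonate: methyl 2-(dimethoxyphosphoryl)-5-(ring B C10)pentanoate (mixture of epimers at the phosphonate carbon) | COC(=O)C(CCC[C@@]1(C)C(=O)CCC2(OCCO2)[C@@H]1CC/C(C)=C/CO[Si](C(C)C)(C(C)C)C(C)C)P(=O)(OC)OC
F6 | step 13 | methyl 7α-hydroxy-15-(triisopropylsilyloxy)labda-8(17),13E-dien-19-oate | C=C1[C@H](O)C[C@@H]2[C@](C)(CCC[C@]2(C)C(=O)OC)[C@H]1CC/C(C)=C/CO[Si](C(C)C)(C(C)C)C(C)C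
F7 | step 13 | methyl 7-oxo-15-(triisopropylsilyloxy)labda-8(17),13E-dien-19-oate | C=C1C(=O)C[C@@H]2[C@](C)(CCC[C@]2(C)C(=O)OC)[C@H]1CC/C(C)=C/CO[Si](C(C)C)(C(C)C)C(C)C
F8 | step 13 | methyl 7β-hydroxy-15-(triisopropylsilyloxy)labda-8(17),13E-dien-19-oate | C=C1[C@@H](O)C[C@@H]2[C@](C)(CCC[C@]2(C)C(=O)OC)[C@H]1CC/C(C)=C/CO[Si](C(C)C)(C(C)C)C(C)C
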